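A small charge of free catalyst, 16 mol% on 0.10 M of substrate, has to carry this flask for 5.0 h, so we follow what each catalyst does rather than what the substrate does.

| setting | south-east | south-west | west | flask |
|---|---|---|---|---|
| substrate | 0.050 M | 0.075 M | 0.10 M | 0.10 M |
| gas | 42 mM (held) | 42 mM (held) | 42 mM (held) | 42 mM (held) |
| free catalyst | 16 mol% | 16 mol% | 32 mol% | 16 mol% |
| remark | run made earlier | run made earlier | run made earlier |  |
| time |  |  |  | 5.0 h |

- south-east (time / h: product / %, substrate / %): 0.250: 0, 92; 0.833: 0, 88; 1.33: 7, 85; 2.00: 8, 74; 3.00: 20, 70
- south-west (time / h: product / %, substrate / %): 0.250: 3, 95; 0.833: 3, 85; 1.33: 8, 83; 2.00: 13, 73; 3.00: 21, 66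
- west (time / h: product / %, substrate / %): 0.250: 0, 77; 0.833: 0, 64; 1.33: 14, 61; 2.00: 27, 48; 3.00: 40, 35

(each reading ± 2 percentage points)

- at the start none of reagent is dissolved
- on the list of suspects stand: substrate + free catalyst -> catalyst intermediate A; catalyst intermediate A -> catalyst intermediate B; reagent + catalyst intermediate B <-> catalyst intermediate C; catalyst intermediate C <-> by-product + catalyst intermediate D; catalyst intermediate D -> catalyst intermediate E; catalyst intermediate E <-> free catalyst + product; gas <-> reagent

1. the product standing at 5.0 h, as a percentage of the substrate charged
2. the change that raises the amount of product at 5.0 h, in percent of the substrate charged most ("none" if none brings more than 2 percentage points) (midnight / winter / dusk / none)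
3. amount of product at 5.0 h, in percent of the substrate charged, after winter

- midnight: doubling the transfer coefficient of the gas, all else as stated
- winter: doubling the saturation concentration of gas, all else as stated
- dusk: doubling the amount of free catalyst, all else as stated

First instants: by 0.833 h the west run has lost 36.0% of its substrate against a loading of 32 mol%, yet reads 0% product. The south-east run has lost 12.0% against 16 mol%. We read this as catalyst taking up substrate, about one load each, before product shows above the scatter.

Middle: product climbs. From 1.33 h to 3.00 h the west run gives 0.487 /h as its turnover frequency, the product made per hour for each catalyst charged. South-east gives 0.487 /h and south-west 0.487 /h, each with the scatter of its readings. So, as read within that scatter, the rate follows the catalyst and is zero order in substrate across these charges. Run back at that slope from its last reading to zero product, the west run gives a lag, as a reading, of 0.431 h.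

End: our reckoning for the flask is turnover frequency times loading times the time after the lag, 35.6%. Even with the whole loading held, that estimate leaves 48.4% of the substrate, so the reckoning has substrate to run on.

The forecast says 35%, slightly below ours, picks dusk, and gives 42% after winter, noting that “Gas was never varied”.

The flask gives 38.9%, and 42.9% after winter. Dusk adds 20 percentage points, winter 4 points and midnight 0.19 points, so dusk stands; a run in which winter gained more than 20 points would overturn that choice.

    substrate + free catalyst → catalyst intermediate A (k = 0.684 /M/min)
    catalyst intermediate A → catalyst intermediate B (k = 0.0467 /min)
    reagent + catalyst intermediate B ⇌ catalyst intermediate C (K = 45.0 /M, k = 1.39 /M/min)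
    catalyst intermediate C ⇌ by-product + catalyst intermediate D (K = 0.0264 M, k = 0.444 /min)
    catalyst intermediate D → catalyst intermediate E (k = 0.188 /min)
    catalyst intermediate E ⇌ free catalyst + product (K = 0.0556 M, k = 0.0462 /min)
    gas ⇌ reagent, rate k7*(csat - [reagent]) (kL = 0.110 /min)

Over the 4.57 h after the lag, the flask's 38.9% means an average turnover frequency of 0.532 /h. Now take the neighbour with 0.040 M of substrate at the same loading. Our reckoning contains no substrate concentration, so it again says 35.6%. That flask gives 32.5%, an average turnover frequency of 0.445 /h, and at 5.00 h it has 40.8% of its catalyst free, more than the 21.8% in the flask at 0.10 M.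

The earlier runs and the new flask are calculated for substances that don't exist; scatter was added.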